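**Strategy.** All three pyran rings are made the same way: a pyrogallol-type phenol is O-propargylated enantioselectively through a copper allenylidene, and the aryl propargyl ether is closed to a 2-aryl-2H-chromene. Face-selective epoxides of that chromene serve as the C4 electrophiles for both interflavan bonds, so the terminal unit enters only as a phenol. Its ring C is made last from the (S)-1-arylpropargyl ether of the trimer-sized phenol. Gold-catalysed 6-endo-dig hydroarylation joins the alkyne terminus to C4a, the one free carbon ortho to O1 and para to the C7 oxygen of ring A. C2 is untouched, and the resulting C3=C4 alkene is then cis-dioxygenated on the aryl face.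

Key step: step 11

Remarks: flavan numbering is used (O1, C2, C3, C4, C4a, C5 to C8, C8a), and α means the ring face that carries the 2-aryl groups. Ph-pybox* is the antipode of 2,6-bis(4-phenyl-4,5-dihydrooxazol-2-yl)pyridine that gives the S ether; it is fixed once on phenol 3. Aldehydes 1 and 4 are taken as catalogue compounds.

Step 1
Reactants: 1 2,3-bis(benzyloxy)benzaldehyde
Product: 3 2,3-bis(benzyloxy)phenol, via aryl formate 2 (not isolated)
Conditions: mCPBA, CH2Cl2, 0 °C to rt; then K2CO3 (cat.), MeOH, rt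
Reagents that add atoms: 3-chloroperoxybenzoic acid, OOC(=O)c1cccc(Cl)c1
Why: Baeyer–Villiger (Dakin-type) oxidation of an electron-rich benzaldehyde, in which the ortho-alkoxyaryl group migrates, followed by methanolysis of the formate; benzyl ethers are inert.

Step 2
Reactants: 4 4-(benzyloxy)benzaldehyde
Product: 5 rac-1-[4-(benzyloxy)phenyl]prop-2-yn-1-ol
Conditions: HC≡CMgBr, THF, 0 °C; then H2O
Reagents that add atoms: ethynylmagnesium bromide, C#C[Mg]Br
Why: Grignard 1,2-addition to the aldehyde; the carbinol may stay racemic because step 4 is enantioconvergent.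

Step 3
Reactants: 5 rac-1-[4-(benzyloxy)phenyl]prop-2-yn-1-ol
Product: 6 rac-1-[4-(benzyloxy)phenyl]prop-2-yn-1-yl acetate
Conditions: Ac2O, Et3N, DMAP (cat.), CH2Cl2, 0 °C
Reagents that add atoms: acetic anhydride, CC(=O)OC(C)=O
Why: O-acylation of the secondary alcohol installs the leaving group needed for copper allenylidene formation.

Step 4
Reactants: 3 2,3-bis(benzyloxy)phenol; 6 rac-1-[4-(benzyloxy)phenyl]prop-2-yn-1-yl acetate
Product: 7 (S)-1,2-bis(benzyloxy)-3-({1-[4-(benzyloxy)phenyl]prop-2-yn-1-yl}oxy)benzene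
Conditions: CuOTf·0.5C6H6 (5 mol %), Ph-pybox* (10 mol %), i-Pr2NEt, THF, −20 °C
Reagents that add atoms: none
Why: Copper-catalysed enantioselective propargylic etherification: both enantiomers of 6 give the same copper allenylidene, and the pybox ligand directs phenoxide attack at the γ-carbon to one face, which sets the future C2 as S.

Step 5
Reactants: 7 (S)-aryl propargyl ether
Product: 8 (2S)-7,8-bis(benzyloxy)-2-[4-(benzyloxy)phenyl]-2H-chromene
Conditions: Ph3PAuNTf2 (3 mol %), CH2Cl2, rt, dark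
Reagents that add atoms: none
Why: Gold-catalysed 6-endo-dig hydroarylation of an aryl propargyl ether at the only free ortho carbon (para to a benzyloxy group); the O–C2 bond is never broken, so the stereocentre is carried over.

Step 6
Reactants: 8 (2S)-chromene
Product: 10 sulfide (2R,3R,4R)-4-(benzylsulfanyl)-7,8-bis(benzyloxy)-2-[4-(benzyloxy)phenyl]chroman-3-ol, via β-epoxide 9 (not isolated)
Conditions: DMDO (1.0 equiv), acetone–CH2Cl2, −40 °C; volatiles removed cold; BnSH (3 equiv), Et3N (cat.), CH2Cl2, −40 to 0 °C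
Reagents that add atoms: dimethyldioxirane, CC1(C)OO1; phenylmethanethiol, SCc1ccccc1
Why: Epoxidation on the face away from the 2-aryl group, then anti (SN2-type) opening of the benzylic epoxide carbon C4 by the thiol, gives 3β-OH and 4α-S (2,3-trans-3,4-trans); the sulfide is a latent C4 leaving group.

Step 7
Reactants: 8 (2S)-chromene
Product: 12 α-epoxide (2R,3R,4R)-7,8-bis(benzyloxy)-2-[4-(benzyloxy)phenyl]-3,4-epoxychromane, via bromohydrin 11 (not isolated)
Conditions: NBS (1.05 equiv), THF–H2O (10:1), 0 °C; then DBU (1.5 equiv), 0 °C; used at once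
Reagents that add atoms: water, O (the bromine of N-bromosuccinimide, O=C1CCC(=O)N1Br, stays only in 11)
Why: Bromohydrin formation (Br+ at C3 anti to the 2-aryl group, water at benzylic C4 anti to Br) and Williamson-type closure with inversion at C3 place the epoxide oxygen on the aryl face, which fixes the 2,3-cis relation of the upper unit.

Step 8
Reactants: 12 α-epoxide; 10 sulfide
Product: 13 hexa-O-benzyl dimer, tri-O-benzylepioritin-(4β→6)-[4α-benzylsulfanyl-tri-O-benzyloritin]
Conditions: BF3·OEt2 (20 mol %), CH2Cl2, −78 °C; 12 added slowly to a threefold excess of 10, unreacted 10 recovered on chromatography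
Reagents that add atoms: none
Why: Lewis acid-promoted Friedel–Crafts opening of the benzylic epoxide, a pure one-to-one addition of the two partners: C6 of 10 (ortho to the 7-benzyloxy group, para to O1) attacks C4 anti to the epoxide oxygen, giving the 4β-aryl 3α-ol (3,4-trans), while the soft sulfide is left alone by the hard Lewis acid.

Step 9
Reactants: 13 hexa-O-benzyl dimer sulfide; 3 2,3-bis(benzyloxy)phenol
Product: 14 octa-O-benzyl trimer phenol, the dimer carrying at C4 (4α) of its oritin unit a 2,3-bis(benzyloxy)-4-hydroxyphenyl group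
Conditions: AgBF4 (1.5 equiv), THF, 0 °C; phenol 3 in eightfold excess
Reagents that add atoms: none
Why: Thiophilic silver activation of the benzylic sulfide gives the C4 cation of the oritin unit, which alkylates phenol 3 para to its hydroxyl (Friedel–Crafts) from the face trans to the 3β-OH, setting 4α.

Step 10
Reactants: 14 octa-O-benzyl trimer phenol; 6 rac-propargylic acetate
Product: 15 nona-O-benzyl (S)-1-[4-(benzyloxy)phenyl]prop-2-yn-1-yl ether of phenol 14
Conditions: CuOTf·0.5C6H6 (10 mol %), Ph-pybox* (20 mol %), i-Pr2NEt, THF, −20 °C; acetate 6 in twofold excess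
Reagents that add atoms: none
Why: The same copper-catalysed enantioselective propargylic etherification as in step 4; the phenoxide outcompetes the two hindered secondary alcohols, and the ligand, not the remote stereocentres, sets the new centre as S.

Step 11
Reactants: 15 nona-O-benzyl aryl propargyl ether
Product: 16 nona-O-benzyl trimer chromene, tri-O-benzylepioritin-(4β→6)-tri-O-benzyloritin-(4α→6)-[(2S)-7,8-bis(benzyloxy)-2-(4-benzyloxyphenyl)-2H-chromene]
Conditions: Ph3PAuNTf2 (5 mol %), CH2Cl2, rt, dark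
Reagents that add atoms: none
Why: The cationic gold phosphine π-activates the terminal alkyne, C4a of ring A attacks the alkyne terminus anti to gold, and rearomatisation with protodeauration leaves the C3=C4 alkene. The closest known reaction is the gold- or platinum-catalysed intramolecular hydroarylation of aryl propargyl ethers to 2H-chromenes. Ring C of the terminal unit is closed in the 6-endo-dig mode by the new C4–C4a bond. No stereocentre is formed, and C2, set in step 10, keeps its configuration because the O1–C2 bond is never broken. The step needs 6-endo over 5-exo closure and attack by C4a alone; the terminal alkyne favours the endo mode, C8 is blocked by its benzyloxy group, C4a is para to the C7 oxygen, and the intramolecular six-ring path should outrun attack by the other electron-rich rings.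

Step 12
Reactants: 16 nona-O-benzyl trimer chromene
Product: 18 nona-O-benzyl trimer 3α,4α-cyclic carbonate, via bromohydrin 17 (not isolated)
Conditions: NBS (1.05 equiv), THF–H2O (10:1), 0 °C; then DBU (3 equiv), CO2 (1 atm), rt
Reagents that add atoms: water, O; carbon dioxide, O=C=O (the bromine of N-bromosuccinimide, O=C1CCC(=O)N1Br, stays only in 17)
Why: Bromohydrin formation as in step 7 followed by carboxylative cyclisation: the C4α carbonate anion (or the α-epoxide and bromide it equilibrates with) closes onto C3 with inversion, and a five-membered carbonate can only be cis-fused, so both oxygens end on the aryl face (3α,4α).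

Step 13
Reactants: 18 nona-O-benzyl trimer cyclic carbonate
Product: 19 nona-O-benzyl ether of the target (all nine phenols benzylated, four secondary OH free)
Conditions: K2CO3, MeOH–THF, rt
Reagents that add atoms: none
Why: Transesterification of the cyclic carbonate frees the cis-diol without touching a stereocentre; it is done before hydrogenolysis because a benzylic carbonate would be cleaved at C4–O by Pd/H2.

Step 14
Reactants: 19 nona-O-benzyl ether of the target
Product: 20 epioritin-(4β→6)-oritin-(4α→6)-epioritin-4α-ol (CNP0140823.2)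
Conditions: H2 (1 atm), Pd(OH)2/C, THF–MeOH, rt; filtered under argon
Reagents that add atoms: none
Why: Hydrogenolysis of nine aryl benzyl ethers, which should cleave much faster than the secondary benzylic C4–OH under neutral conditions; the interflavan C–C bonds are inert.

**Compound list**

1 | 2,3-bis(benzyloxy)benzaldehyde | O=Cc1cccc(OCc2ccccc2)c1OCc1ccccc1 | starting material
2 | 2,3-bis(benzyloxy)phenyl formate | O=COc1cccc(OCc2ccccc2)c1OCc1ccccc1 | intermediate
3 | 2,3-bis(benzyloxy)phenol | Oc1cccc(OCc2ccccc2)c1OCc1ccccc1 | intermediate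
4 | 4-(benzyloxy)benzaldehyde | O=Cc1ccc(OCc2ccccc2)cc1 | starting material
5 | rac-1-[4-(benzyloxy)phenyl]prop-2-yn-1-ol | C#CC(O)c1ccc(OCc2ccccc2)cc1 | intermediate
6 | rac-1-[4-(benzyloxy)phenyl]prop-2-yn-1-yl acetate | C#CC(OC(C)=O)c1ccc(OCc2ccccc2)cc1 | intermediate
7 | (S)-1,2-bis(benzyloxy)-3-({1-[4-(benzyloxy)phenyl]prop-2-yn-1-yl}oxy)benzene | c1ccc(OCc2ccccc2)c(OCc2ccccc2)c1O[C@H](c1ccc(OCc2ccccc2)cc1)C#C | intermediate
8 | (2S)-7,8-bis(benzyloxy)-2-[4-(benzyloxy)phenyl]-2H-chromene | c1cc2c(c(OCc3ccccc3)c1OCc1ccccc1)O[C@H](c1ccc(OCc3ccccc3)cc1)C=C2 | intermediate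
9 | β-epoxide, (2R,3S,4S)-7,8-bis(benzyloxy)-2-[4-(benzyloxy)phenyl]-3,4-epoxychromane (epoxide trans to the aryl group) | c1cc2c(c(OCc3ccccc3)c1OCc1ccccc1)O[C@H](c1ccc(OCc3ccccc3)cc1)[C@H]1O[C@@H]21 | intermediate
10 | (2R,3R,4R)-4-(benzylsulfanyl)-7,8-bis(benzyloxy)-2-[4-(benzyloxy)phenyl]chroman-3-ol (2,3-trans-3,4-trans) | c1cc2c(c(OCc3ccccc3)c1OCc1ccccc1)O[C@H](c1ccc(OCc3ccccc3)cc1)[C@@H](O)[C@@H]2SCc1ccccc1 | intermediate
11 | (2R,3S,4R)-3-bromo-7,8-bis(benzyloxy)-2-[4-(benzyloxy)phenyl]chroman-4-ol (3β-Br, 4α-OH) | c1cc2c(c(OCc3ccccc3)c1OCc1ccccc1)O[C@H](c1ccc(OCc3ccccc3)cc1)[C@@H](Br)[C@@H]2O | intermediate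
12 | α-epoxide, (2R,3R,4R)-7,8-bis(benzyloxy)-2-[4-(benzyloxy)phenyl]-3,4-epoxychromane (epoxide cis to the aryl group) | c1cc2c(c(OCc3ccccc3)c1OCc1ccccc1)O[C@H](c1ccc(OCc3ccccc3)cc1)[C@@H]1O[C@H]21 | intermediate
13 | hexa-O-benzyl dimer: 7,8,4'-tri-O-benzylepioritin-(4β→6)-[4α-benzylsulfanyl-7,8,4'-tri-O-benzyloritin]; upper unit 2,3-cis-3,4-trans, lower unit 2,3-trans-3,4-trans, both 3-OH free | O(Cc5ccccc5)c1ccc([C@H]2Oc3c(ccc(OCc5ccccc5)c3OCc5ccccc5)[C@H](c3cc4c(c(OCc5ccccc5)c3OCc5ccccc5)O[C@H](c3ccc(OCc5ccccc5)cc3)[C@@H](O)[C@@H]4SCc5ccccc5)[C@H]2O)cc1 | intermediate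
14 | octa-O-benzyl trimer phenol: the dimer of 13 with the 4α-sulfide replaced by a 2,3-bis(benzyloxy)-4-hydroxyphenyl group bonded through its C1 | O(Cc5ccccc5)c1ccc([C@H]2Oc3c(ccc(OCc5ccccc5)c3OCc5ccccc5)[C@H](c3cc4c(c(OCc5ccccc5)c3OCc5ccccc5)O[C@H](c3ccc(OCc5ccccc5)cc3)[C@@H](O)[C@@H]4c3ccc(O)c(OCc5ccccc5)c3OCc5ccccc5)[C@H]2O)cc1 | intermediate
15 | nona-O-benzyl aryl propargyl ether: (S)-1-[4-(benzyloxy)phenyl]prop-2-yn-1-yl ether of the phenol of 14 | O(Cc5ccccc5)c1ccc([C@H]2Oc3c(ccc(OCc5ccccc5)c3OCc5ccccc5)[C@H](c3cc4c(c(OCc5ccccc5)c3OCc5ccccc5)O[C@H](c3ccc(OCc5ccccc5)cc3)[C@@H](O)[C@@H]4c3ccc(O[C@H](c6ccc(OCc5ccccc5)cc6)C#C)c(OCc5ccccc5)c3OCc5ccccc5)[C@H]2O)cc1 | intermediate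
16 | nona-O-benzyl trimer chromene: tri-O-benzylepioritin-(4β→6)-tri-O-benzyloritin-(4α→6)-[(2S)-7,8-bis(benzyloxy)-2-(4-benzyloxyphenyl)-2H-chromene] | O(Cc5ccccc5)c1ccc([C@H]2Oc3c(ccc(OCc5ccccc5)c3OCc5ccccc5)[C@H](c3cc4c(c(OCc5ccccc5)c3OCc5ccccc5)O[C@H](c3ccc(OCc5ccccc5)cc3)[C@@H](O)[C@@H]4c3cc4c(c(OCc5ccccc5)c3OCc5ccccc5)O[C@H](c3ccc(OCc5ccccc5)cc3)C=C4)[C@H]2O)cc1 | intermediate
17 | trimer bromohydrin: 16 with 3β-Br and 4α-OH added across C3=C4 of the terminal unit | O(Cc5ccccc5)c1ccc([C@H]2Oc3c(ccc(OCc5ccccc5)c3OCc5ccccc5)[C@H](c3cc4c(c(OCc5ccccc5)c3OCc5ccccc5)O[C@H](c3ccc(OCc5ccccc5)cc3)[C@@H](O)[C@@H]4c3cc4c(c(OCc5ccccc5)c3OCc5ccccc5)O[C@H](c3ccc(OCc5ccccc5)cc3)[C@@H](Br)[C@@H]4O)[C@H]2O)cc1 | intermediate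
18 | trimer cyclic carbonate: 3α,4α-carbonate of the terminal unit of 19 | O(Cc5ccccc5)c1ccc([C@H]2Oc3c(ccc(OCc5ccccc5)c3OCc5ccccc5)[C@H](c3cc4c(c(OCc5ccccc5)c3OCc5ccccc5)O[C@H](c3ccc(OCc5ccccc5)cc3)[C@@H](O)[C@@H]4c3cc4c(c(OCc5ccccc5)c3OCc5ccccc5)O[C@H](c3ccc(OCc5ccccc5)cc3)[C@@H]6OC(=O)O[C@H]46)[C@H]2O)cc1 | intermediate
19 | nona-O-benzyl ether of 20 (7,8,4'-tri-O-benzyl on each unit; terminal unit 2,3-cis-3,4-cis diol) | O(Cc5ccccc5)c1ccc([C@H]2Oc3c(ccc(OCc5ccccc5)c3OCc5ccccc5)[C@H](c3cc4c(c(OCc5ccccc5)c3OCc5ccccc5)O[C@H](c3ccc(OCc5ccccc5)cc3)[C@@H](O)[C@@H]4c3cc4c(c(OCc5ccccc5)c3OCc5ccccc5)O[C@H](c3ccc(OCc5ccccc5)cc3)[C@H](O)[C@@H]4O)[C@H]2O)cc1 | intermediate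
20 | epioritin-(4β→6)-oritin-(4α→6)-epioritin-4α-ol; upper unit (2R,3R,4S), middle unit (2R,3S,4R), terminal unit (2R,3R,4R) | Oc1ccc([C@H]2Oc3c(ccc(O)c3O)[C@H](c3cc4c(c(O)c3O)O[C@H](c3ccc(O)cc3)[C@@H](O)[C@@H]4c3cc4c(c(O)c3O)O[C@H](c3ccc(O)cc3)[C@H](O)[C@@H]4O)[C@H]2O)cc1 | target

**Totals.** 14 steps in all. The longest linear sequence is 12 steps (steps 2, 3, 4, 5, 6, 8, 9, 10, 11, 12, 13, 14, from aldehyde 4).

**Steps most likely to fail**

Step 11 (key step). The gold cation may ionise the doubly activated propargylic O1–C2 bond instead of activating the alkyne, which would erode the C2 configuration or cleave the ether. Closure could also take the exo course, or the catalyst could be held back by the many ether oxygens. The fallback closes the same ring through O1–C2 instead, without any propargylic ether, and sets out from phenol 14. Magnesium-mediated ortho-formylation (MgCl2, Et3N, paraformaldehyde, THF, reflux) can only occur at C4a and should give the trimer salicylaldehyde F4. Heating F4 with (E)-2-[4-(benzyloxy)phenyl]vinylboronic acid and catalytic dibenzylamine in dioxane at 90 °C (Petasis-type condensation, loss of the amine, oxa-6π electrocyclisation) should give chromene 16 together with the trimer 2-epi-chromene F5. The two are diastereomers and would be separated by preparative HPLC, and the route is rejoined at 16. The price is that C2 of the terminal unit is no longer catalyst-controlled.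

Step 9. The cation may be captured ortho instead of para to the phenol hydroxyl, on oxygen, or from the β face. It may also be captured by the free C6 of the upper unit of another dimer, which leads to chain growth. The fallback moves the arylation to the monomer stage, where isomers are cheap to separate, and sets out from chromene 8. Compound 8 is epoxidised with dimethyldioxirane to 9, which after removal of acetone is opened by phenol 3 (5 equiv, BF3·OEt2 cat., CH2Cl2, −78 °C) to the 4α-arylflavan-3-ol phenol F1. The phenol of F1 is masked with pivaloyl chloride and Et3N as the monomer aryl pivalate F2, which damps the pendant ring. F2 then replaces sulfide 10 as the nucleophile toward α-epoxide 12 (BF3·OEt2 cat., −78 °C) to give the trimer pivalate F3. K2CO3 in MeOH removes the pivalate and returns phenol 14.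

Step 12. NBS may brominate the electron-rich arenes, and water may add cis to bromine. Displacement at C3 may be diverted into a 1,2-shift of the C2 aryl group, or HBr may be lost toward a flavylium ion. The fallback sets out from chromene 16 and uses the Woodward cis-hydroxylation (I2, AgOAc, AcOH–H2O, rt). The iodonium ion forms anti to the aryl group, acetate adds at C4, and silver-assisted closure gives the cis-fused acetoxonium ion on the aryl face. Its hydrolysis should give the trimer cis-hydroxy acetate F6, which K2CO3 in MeOH converts into 19. Any aryl iodide formed on the way would be removed in the final hydrogenolysis.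

**Further compounds**

F1 | step 9 | (2,3-trans-3,4-trans)-4α-[2,3-bis(benzyloxy)-4-hydroxyphenyl]-7,8-bis(benzyloxy)-2-[4-(benzyloxy)phenyl]chroman-3-ol, 2R series | c1cc2c(c(OCc3ccccc3)c1OCc1ccccc1)O[C@H](c1ccc(OCc3ccccc3)cc1)[C@@H](O)[C@@H]2c1ccc(O)c(OCc3ccccc3)c1OCc1ccccc1
F2 | step 9 | aryl pivalate of F1 | c1cc2c(c(OCc3ccccc3)c1OCc1ccccc1)O[C@H](c1ccc(OCc3ccccc3)cc1)[C@@H](O)[C@@H]2c1ccc(OC(=O)C(C)(C)C)c(OCc3ccccc3)c1OCc1ccccc1
F3 | step 9 | aryl pivalate of trimer phenol 14 | O(Cc5ccccc5)c1ccc([C@H]2Oc3c(ccc(OCc5ccccc5)c3OCc5ccccc5)[C@H](c3cc4c(c(OCc5ccccc5)c3OCc5ccccc5)O[C@H](c3ccc(OCc5ccccc5)cc3)[C@@H](O)[C@@H]4c3ccc(OC(=O)C(C)(C)C)c(OCc5ccccc5)c3OCc5ccccc5)[C@H]2O)cc1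
F4 | step 11 | trimer salicylaldehyde: 14 with CHO on the carbon ortho to the phenol OH | O(Cc5ccccc5)c1ccc([C@H]2Oc3c(ccc(OCc5ccccc5)c3OCc5ccccc5)[C@H](c3cc4c(c(OCc5ccccc5)c3OCc5ccccc5)O[C@H](c3ccc(OCc5ccccc5)cc3)[C@@H](O)[C@@H]4c3cc(C=O)c(O)c(OCc5ccccc5)c3OCc5ccccc5)[C@H]2O)cc1
F5 | step 11 | C2 epimer of 16 in the terminal chromene unit (2R) | O(Cc5ccccc5)c1ccc([C@H]2Oc3c(ccc(OCc5ccccc5)c3OCc5ccccc5)[C@H](c3cc4c(c(OCc5ccccc5)c3OCc5ccccc5)O[C@H](c3ccc(OCc5ccccc5)cc3)[C@@H](O)[C@@H]4c3cc4c(c(OCc5ccccc5)c3OCc5ccccc5)O[C@@H](c3ccc(OCc5ccccc5)cc3)C=C4)[C@H]2O)cc1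
F6 | step 12 | 3-O-acetate of 19 at the terminal unit (3α-OAc, 4α-OH) | O(Cc5ccccc5)c1ccc([C@H]2Oc3c(ccc(OCc5ccccc5)c3OCc5ccccc5)[C@H](c3cc4c(c(OCc5ccccc5)c3OCc5ccccc5)O[C@H](c3ccc(OCc5ccccc5)cc3)[C@@H](O)[C@@H]4c3cc4c(c(OCc5ccccc5)c3OCc5ccccc5)O[C@H](c3ccc(OCc5ccccc5)cc3)[C@H](OC(C)=O)[C@@H]4O)[C@H]2O)cc1
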